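The runs were computed with constants of no real substance; noise was put on by code.

A small charge of substrate, 0.10 M against 0.500 M of reagent, follows one percentage curve at both sizes tried: the midnight run at 0.20 M gives 11.9% at 12.0 min, between the winter run's 11.3% at 10.0 min and 15.0% at 15.0 min. So the readings look first order in substrate at a given age of the flask, pseudo-first-order in the usual term, and exposures add. Winter's last reading gives 0.464, and this number, the exposure E_w, the natural logarithm of substrate charged over substrate unreacted after 120 min, is what I carry. It comes ever more slowly: 0.120 in the first 10.0 min, but from 0.412 at 80.0 min only 0.0511 more by the end. I read that as reagent ageing.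

| flask | substrate | reagent | temperature | remark | time |
|---|---|---|---|---|---|
| winter | 0.10 M | 0.50 M | 25 °C | run made earlier |  |
| midnight | 0.20 M | 0.50 M | 25 °C | run made earlier |  |
| green | 0.10 M | 0.500 M |  | everything together at the start at 5 °C, warmed to 25 °C at 50 min | 2.0 h |
| red | 0.10 M (in portions, 3, over 50 min) | 0.500 M | 25 °C | first portion at the start, last at 50 min | 2.0 h |
| ochre | 0.10 M (fed, over 50 min) | 0.500 M |  | the addition at 5 °C, then warmed to 25 °C; the feed brings no volume worth counting | 2.0 h |
| violet | 0.10 M (fed, over 50 min) | 0.500 M | 25 °C | all else is in the flask from the start; the feed brings no volume worth counting | 2.0 h |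
| grey | 0.10 M | 0.500 M (fed, over 50 min) | 25 °C | all else is in the flask from the start; the feed brings no volume worth counting | 2.0 h |

| run | time / min | product / % |
|---|---|---|
| winter | 10.0 | 11.3 |
| winter | 15.0 | 15.0 |
| winter | 25.0 | 20.7 |
| winter | 40.0 | 25.8 |
| winter | 80.0 | 33.8 |
| winter | 120 | 37.1 |
| midnight | 1.00 | 1.7 |
| midnight | 1.50 | 1.6 |
| midnight | 2.50 | 3.0 |
| midnight | 4.00 | 5.8 |
| midnight | 8.00 | 8.9 |
| midnight | 12.0 | 11.9 |

(scatter of a reading: 0.3 percentage points)

- a reading or a percentage of product counts all its forms, free or not
- the earlier runs do not show what temperature does; that part of a forecast is a guess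

- the flask with the highest amount of product, in percent of the substrate charged ("all alike" if they lie within 1.5 percentage points) (green / red / ochre / violet / grey / all alike)
- final product, as a percentage of the substrate charged, in green
- final product, as a percentage of the substrate charged, in red
- final product, as a percentage of the substrate charged, in ochre
- final product, as a percentage of the substrate charged, in violet
- final product, as a percentage of the substrate charged, in grey

Take grey, where the reagent is fed over 50 min, and suppose each parcel of reagent adds exposure along the winter curve from its own entry. From above: had every parcel entered at the start, you get E_w, so 37.1% product. From below: had every parcel entered at the end of the feed, you get 70.0 min of curve. The chord from 0.298 at 40.0 min to the reading at 80.0 min lies under a curve bending this way, so exposure is at least 0.384, or 31.9% product.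

Now tighten. The parcels enter evenly, so grey is E_w minus a small correction, the mean exposure lost. By hand that mean is 0.430, a correction of 0.0335, so I commit to 35.0%. Substrate fed late meets the tail instead: entering at 40.0 min it gets 0.165, so I put violet and red below grey. The runs do not price the cold in green and ochre, and I name grey first.

The forecast named green first at 36%, put ochre at 30%, red at 23% and violet at 22%, and gave grey 35%, a figure inside my bracket, with the words “Feeding reagent keeps it fresher”.

The flasks give grey first at 37.1%, then green 30.7%, ochre 27.8%, red 24.6% and violet 23.4%. Grey stands at the top of the bracket, 2.1 percentage points above my figure.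

    substrate + reagent → product, rate k1*[substrate]*[reagent]^1.5 (k = 7.04 × 10⁻⁴ /M^1.5/s, Ea = 69.0 kJ/mol)
    2 reagent → homo dimer (k = 5.38 × 10⁻⁴ /M/s, Ea = 52.0 kJ/mol)
    crystals ⇌ product, rate k3*(cs3 - [product]) while solid is left; crystals form when [product] > cs3 (solubility = 2.70 mM, k = 0.00168 /s)
    (constants at 25 °C)

Grey's 62.9% of substrate left means an exposure of 0.463, beside E_w. Now keep a flask like grey at 50 °C and take the same logarithm. Its 72.1% of product means an exposure of 1.28, which is 2.75 times E_w, while the product percentage grew by a factor of 1.94. At 0 °C the same step on 7.75% gives 0.0807. The warm flask ends with 6.16% of its reagent charge left.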